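## Structural features

- The target is one ten-membered carbocycle, numbered here C1(Me)=C2–C3(OH)–C4(iPr)–C5(OAr)–C6–C7(Me)=C8–C9–C10. The isopropyl carbons are C11 (methine on C4), C12 and C13, and the only other ring is the 4-hydroxybenzoyl group on the C5 oxygen.
- Both ring alkenes are trisubstituted and Z, so the ring is a Z,Z-1,5-diene whose two halves meet at the C9–C10 bond.
- C3 (S), C4 (R) and C5 (R) are contiguous. The C3 hydroxyl and C4 isopropyl are trans on the ring, as are C4 isopropyl and C5 acyloxy, so the two oxygens are cis-1,3.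
- Fragile points are the allylic C3 alcohol, the medium-ring diene (acid invites transannular cyclisation), the C5 ester next to a free cis-1,3 hydroxyl (base-promoted acyl shift) and the free phenol.
- The difficulty is the combination of a ten-membered ring, two Z trisubstituted alkenes, three adjacent stereocentres and the need to tell the C3 oxygen from the C5 oxygen.
- The key step exploits the C3 carbinol, which is allylic to C1=C2 and vicinal to the branched C4. If C11 is an isopropenyl carbon, C3–C4 is the bond a [2,3]-Wittig shift makes, and the C3 oxygen was an ether oxygen bound to C12 in a thirteen-membered ring containing O, C12 and C11.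

## Logic of the disconnections

33 ⇒ 32. The two O–Si bonds (C3–O and the phenol O) are cut last because the free allylic alcohol and phenol are the most sensitive groups. One operation removes both. The forward step needs a fluoride source that is not basic, so that the C5 ester does not shift to the cis C3 hydroxyl.

32 ⇒ 27 + 30. The acyl C–O bond at C5 is cut because the ester is the only link between carbocycle and arene. This leaves a ring fragment and 30, which comes from 28 in one flask. The forward step must acylate a hindered secondary alcohol next to the C4 isopropyl group while C3 stays capped.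

27 ⇒ 26 ⇒ 25. Two O–Si bonds are exchanged so that C5 becomes free and C3 protected. This is where the precursor design is changed: C5 carries a triethylsilyl group through the key step, so C3 can take the sturdier tert-butyldimethylsilyl group and C5 can be freed by mild acid. That avoids forcing a tert-butyldiphenylsilyl group onto the hindered C3 hydroxyl and removing it later beside the ester. The forward steps need selective acid cleavage of one silyl ether.

25 ⇒ 24. The C11–C12 single bond is traced back to the isopropenyl alkene, which is what the sigmatropic step delivers. The forward hydrogenation must take the 1,1-disubstituted alkene and leave two trisubstituted ring alkenes.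

24 ⇒ 22. C3–C4 is cut and O is reconnected to C12. The strained ten-membered ring and two stereocentres (C3, C4) are traded for a thirteen-membered diallyl ether with one stereocentre (C5). The forward step needs lithiation at C3 only, E geometry at C4=C11, and control of the C4 face by C5.

22 ⇒ 21 ⇒ 20 ⇒ 19. The O–C3 ether bond is cut, giving an open chain with a C3 chloride and a C12 alcohol. The chain has the (2Z,6Z,10E)-farnesane skeleton with oxygens at both ends. The forward step is a macro-etherification at high dilution, and the two primary allylic oxygens must be addressed one after the other (chloride first, then release of C12–OH).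

19 ⇒ 14 + 17. C10–C1 is cut between an sp3 and an sp2 carbon. This splits off the C1–C3 unit as 17, whose iodine already defines the Z geometry of C1=C2. The forward step needs hydroboration at C10 only and coupling with retention.

14 ⇒ 13 ⇒ 11 ⇒ 10. C9=C10 is cut (methylenation), which reveals a lactol and then an unsaturated six-membered lactone. The ring guarantees that C6 and C9 are cis on C7=C8. The forward step must open the lactol and olefinate without Z to E isomerisation.

10 ⇒ 9 ⇒ 8. C8=C9 is cut (ring-closing metathesis) together with the acyl–O bond. This gives a homoallylic alcohol whose only stereocentre is C5. The metathesis must prefer the 1,1-disubstituted alkene over C4=C11.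

8 ⇒ 6. C5–C6 is cut, leaving an achiral enal and a methallyl nucleophile. The forward step sets C5 (R) by reagent control.

6 ⇒ 4 ⇒ 3 ⇒ 1, and 17 ⇒ 15. The formyl carbon (C5) and the C11 methyl are removed from a three-carbon alkyne. For 17, iodine and hydride are removed from a four-carbon alkynol. Both alkene geometries then follow from the syn or anti course of the carbometalation or hydrometalation.

## Other disconnections considered

Alternative 1: The cut is C9–C10, the doubly allylic bond. In the forward step the open-chain chloro sulfone A2 is deprotonated at C10 by a potassium amide at high dilution, and the sulfonyl carbanion displaces the C9 chloride to give the ten-membered sulfone A1.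
- In favour: the new bond is a plain sp3–sp3 link far from the stereotriad, and C3, C4 and C5 are fixed beforehand in an open chain by substrate-independent methods. In A1 the C3 and C5 oxygens already carry different groups, so no protecting-group exchange is needed on the ring. On this point it is better than the chosen plan.
- Against: a ten-membered ring must be closed directly against transannular strain, with SN2′ attack, elimination and oligomerisation as competitors. The stereotriad with its isopropyl branch has to be built in the open chain between two Z trisubstituted alkenes. The sulfonyl group must then be removed reductively next to C1=C2, where alkene migration is a known hazard.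
- Comparison: both plans rest on a stabilised carbanion and both need the Z alkenes beforehand (equal). The chosen plan closes an unstrained thirteen-membered ring and pays for the ring strain in the sigmatropic step, so it should be safer at ring closure and shorter overall. A1 is safer for the predictability of the stereocentres.

Alternative 2: The cuts are C3–C4 and C5–C6, with C3–C6 as a temporary bond. The dienone A4 is converted to its silyl dienol ether A5, which adds the ketene A6 in a [2+2] sense. Reductive dechlorination and desilylation then trigger retro-aldol opening to the dione A3.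
- In favour: the carbon skeleton arises in very few steps, no macrocyclisation is needed, and both Z alkenes are inherited from the eight-membered ring. On step count to the carbocycle and on alkene geometry it is better than the chosen plan. The C3 ketone of A3 is conjugated and the C5 ketone is not, which offers a handle for telling the two oxygens apart.
- Against: A3 has no fixed stereocentre. C4 is epimerisable and the dione will enolise. Three stereocentres would have to be set by reductions on a flexible ring, in the all-trans sense and in one enantiomeric series, and no dependable method for that is evident. Site selectivity of the ketene addition to A5 and self-condensation of A6 add risk.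
- Comparison: the mechanism (cycloaddition then fragmentation) is attractive and economical. The chosen plan derives C3 and C4 from one secure stereocentre in the ring-forming event, which this target needs more than brevity.

Alternative 3: The cut is C4–C5. The bromo aldehyde A8 is treated with a divalent chromium salt at high dilution, and the allylchromium adds through C4 to the C5 aldehyde to give the dienol A7.
- In favour: the ring and two stereocentres form together, and the anti preference of allylchromium additions does not depend on the halide geometry, matching the trans C4/C5 relationship. A7 has C5–OH free and C3–O silylated, which is exactly what the ester needs. The endgame would be about three steps shorter than in the chosen plan, so on this point it is better.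
- Against: a ten-membered ring is closed directly with stoichiometric chromium. Facial control rests on the C3 stereocentre on the allyl metal, which is less predictable than control from an allylic C–O bond on the acceptor. A8 combines a β,γ-unsaturated aldehyde (prone to conjugation) with an allylic bromide, and C3 must first be made enantioselectively in the open chain.
- Comparison: both plans leave an isopropenyl group to hydrogenate (equal). The chosen plan has the easier ring closure and a better-founded stereochemical model; Alternative 3 has the shorter finish.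

Key step: step 15

## Route

Step 1
Reactants: 1 prop-2-yn-1-ol
Product: 3 (E)-3-iodo-2-methylprop-2-en-1-ol, via alkenylalane 2 (not isolated)
Conditions: Me3Al, Cp2ZrCl2 (cat.), CH2Cl2, 0 °C to rt; then I2, THF, −30 to 0 °C; aq. K2CO3
Reagents that add atoms: trimethylaluminium C[Al](C)C; iodine II
Why: Zirconium-catalysed carboalumination (Negishi) adds methyl and aluminium syn with aluminium on the terminal carbon; iodinolysis with retention fixes the E geometry of the future C4=C11.

Step 2
Reactants: 3 (E)-3-iodo-2-methylprop-2-en-1-ol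
Product: 4 1-{[(E)-3-iodo-2-methylprop-2-enyl]oxymethyl}-4-methoxybenzene
Conditions: NaH, 4-methoxybenzyl chloride, Bu4NI (cat.), THF/DMF, 0 °C to rt
Reagents that add atoms: 4-methoxybenzyl chloride COc1ccc(CCl)cc1
Why: Williamson etherification of a primary allylic alkoxide; the 4-methoxybenzyl ether survives the organolithium, borane, ruthenium and hydride steps and is later removed oxidatively beside silyl ethers.

Step 3
Reactants: 4 1-{[(E)-3-iodo-2-methylprop-2-enyl]oxymethyl}-4-methoxybenzene
Product: 6 (E)-4-(4-methoxybenzyloxy)-3-methylbut-2-enal, via alkenyllithium 5 (not isolated)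
Conditions: t-BuLi (2.1 equiv), Et2O, −78 °C; DMF, −78 to 0 °C; aq. NH4Cl
Reagents that add atoms: N,N-dimethylformamide CN(C)C=O
Why: Iodine–lithium exchange at −78 °C outruns any attack on the benzylic ether and keeps the alkene geometry; formylation of the alkenyllithium gives the E enal, whose carbonyl carbon is C5.

Step 4
Reactants: 6 (E)-4-(4-methoxybenzyloxy)-3-methylbut-2-enal
Product: 8 (2E,4R)-1-(4-methoxybenzyloxy)-2,6-dimethylhepta-2,6-dien-4-ol, via borinic ester 7 (not isolated)
Conditions: (+)-Ipc2BOMe, CH2=C(Me)CH2MgCl, Et2O, −78 °C to rt; then 6, −78 °C; NaOH, H2O2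
Reagents that add atoms: 2-methylallylmagnesium chloride CC(=C)C[Mg]Cl
Why: Brown asymmetric methallylboration through a chair six-membered transition state; the borane derived from (−)-α-pinene attacks the Re face of the enal and sets C5 as R, the only stereocentre carried into the macrocycle.

Step 5
Reactants: 8 (2E,4R)-1-(4-methoxybenzyloxy)-2,6-dimethylhepta-2,6-dien-4-ol
Product: 9 (2E,4R)-1-(4-methoxybenzyloxy)-2,6-dimethylhepta-2,6-dien-4-yl prop-2-enoate
Conditions: acryloyl chloride, Et3N, DMAP (cat.), CH2Cl2, −20 to 0 °C
Reagents that add atoms: acryloyl chloride C=CC(Cl)=O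
Why: DMAP-catalysed acylation of a secondary alcohol; the acrylate brings C8 and C9 and ties them to the C5 oxygen so that the next ring closure can only give the Z alkene.

Step 6
Reactants: 9 (2E,4R)-1-(4-methoxybenzyloxy)-2,6-dimethylhepta-2,6-dien-4-yl prop-2-enoate
Product: 10 (6R)-6-[(E)-3-(4-methoxybenzyloxy)-2-methylprop-1-enyl]-4-methyl-5,6-dihydro-2H-pyran-2-one
Conditions: second-generation Grubbs catalyst (5 mol%), CH2Cl2 (5 mM), 40 °C
Reagents that add atoms: none
Why: Ring-closing metathesis of an acrylate with a 1,1-disubstituted alkene to the six-membered unsaturated lactone; the ring holds C6 and C9 cis on C7=C8 (the Z geometry of the target), and the internal trisubstituted C4=C11 alkene should be too hindered to compete.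

Step 7
Reactants: 10 (6R)-6-[(E)-3-(4-methoxybenzyloxy)-2-methylprop-1-enyl]-4-methyl-5,6-dihydro-2H-pyran-2-one
Product: 11 (6R)-6-[(E)-3-(4-methoxybenzyloxy)-2-methylprop-1-enyl]-4-methyl-5,6-dihydro-2H-pyran-2-ol
Conditions: i-Bu2AlH (1.1 equiv), CH2Cl2, −78 °C; aq. potassium sodium tartrate
Reagents that add atoms: none
Why: 1,2-Reduction of the lactone carbonyl stops at the lactol because the tetrahedral aluminium alkoxide is stable in the cold.

Step 8
Reactants: 11 (6R)-6-[(E)-3-(4-methoxybenzyloxy)-2-methylprop-1-enyl]-4-methyl-5,6-dihydro-2H-pyran-2-ol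
Product: 13 (3Z,6R,7E)-9-(4-methoxybenzyloxy)-4,8-dimethylnona-1,3,7-trien-6-ol, via hydroxy enal 12 (not isolated)
Conditions: Ph3PCH3Br, KN(SiMe3)2 (3 equiv each), THF, 0 °C; then 11, 0 °C to rt
Reagents that add atoms: methyltriphenylphosphonium bromide C[P+](c1ccccc1)(c1ccccc1)c1ccccc1.[Br-]
Why: Wittig methylenation of a lactol through its open hydroxy enal tautomer adds C10 as a terminal methylene; the Z geometry of C7=C8 is carried over from the ring.

Step 9
Reactants: 13 (3Z,6R,7E)-9-(4-methoxybenzyloxy)-4,8-dimethylnona-1,3,7-trien-6-ol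
Product: 14 (3Z,6R,7E)-9-(4-methoxybenzyloxy)-4,8-dimethyl-6-(triethylsilyloxy)nona-1,3,7-triene
Conditions: Et3SiCl, imidazole, DMF, 0 °C
Reagents that add atoms: chlorotriethylsilane CC[Si](Cl)(CC)CC
Why: Silylation of the secondary allylic alcohol; triethylsilyl is chosen because mild acid can later remove it from C5 in the presence of the tert-butyldimethylsilyl group placed on C3.

Step 10
Reactants: 15 but-2-yn-1-ol
Product: 17 (Z)-3-iodobut-2-en-1-ol, via cyclic alanate 16 (not isolated)
Conditions: NaAlH2(OCH2CH2OMe)2, THF, 0 °C to rt; EtOAc; then I2, THF, −78 to 0 °C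
Reagents that add atoms: iodine II
Why: Hydroxyl-directed trans-hydroalumination of the propargylic alcohol puts aluminium on the distal carbon, cis to the carbinol carbon; iodinolysis with retention gives the Z iodoalkene that becomes C1=C2.

Step 11
Reactants: 14 (3Z,6R,7E)-9-(4-methoxybenzyloxy)-4,8-dimethyl-6-(triethylsilyloxy)nona-1,3,7-triene; 17 (Z)-3-iodobut-2-en-1-ol
Product: 19 (2Z,6Z,9R,10E)-12-(4-methoxybenzyloxy)-3,7,11-trimethyl-9-(triethylsilyloxy)dodeca-2,6,10-trien-1-ol, via alkylborane 18 (not isolated)
Conditions: 9-BBN-H (1.2 equiv), THF, 0 °C to rt; then 17, PdCl2(dppf) (5 mol%), AsPh3, Cs2CO3, DMF/H2O, rt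
Reagents that add atoms: none
Why: 9-BBN-H adds only to the terminal CH2 of the diene (anti-Markovnikov, least hindered alkene), and the B-alkyl Suzuki–Miyaura coupling with the iodoalkene goes with retention, so C10–C1 forms with C1=C2 Z; the free hydroxyl and the silyl ether tolerate aqueous carbonate.

Step 12
Reactants: 19 (2Z,6Z,9R,10E)-12-(4-methoxybenzyloxy)-3,7,11-trimethyl-9-(triethylsilyloxy)dodeca-2,6,10-trien-1-ol
Product: 20 (2Z,6Z,9R,10E)-1-chloro-12-(4-methoxybenzyloxy)-3,7,11-trimethyl-9-(triethylsilyloxy)dodeca-2,6,10-triene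
Conditions: N-chlorosuccinimide, Me2S, CH2Cl2, −30 to 0 °C
Reagents that add atoms: N-chlorosuccinimide O=C1CCC(=O)N1Cl
Why: Corey–Kim chlorination converts a primary allylic alcohol into the chloride under neutral conditions, without allylic transposition or loss of Z geometry.

Step 13
Reactants: 20 (2Z,6Z,9R,10E)-1-chloro-12-(4-methoxybenzyloxy)-3,7,11-trimethyl-9-(triethylsilyloxy)dodeca-2,6,10-triene
Product: 21 (2E,4R,6Z,10Z)-12-chloro-2,6,10-trimethyl-4-(triethylsilyloxy)dodeca-2,6,10-trien-1-ol
Conditions: DDQ, CH2Cl2/pH 7 phosphate buffer, 0 °C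
Reagents that add atoms: none
Why: Oxidative cleavage of the 4-methoxybenzyl ether in a buffered two-phase medium should leave the allylic chloride, the triethylsilyl ether and the trisubstituted alkenes untouched.

Step 14
Reactants: 21 (2E,4R,6Z,10Z)-12-chloro-2,6,10-trimethyl-4-(triethylsilyloxy)dodeca-2,6,10-trien-1-ol
Product: 22 (3Z,7Z,10R,11E)-4,8,12-trimethyl-10-(triethylsilyloxy)-1-oxacyclotrideca-3,7,11-triene
Conditions: NaH, Bu4NI (cat.), THF, 65 °C, slow addition (2 mM final)
Reagents that add atoms: none
Why: Intramolecular Williamson etherification at high dilution; the primary C12 alkoxide displaces the primary allylic C3 chloride in an SN2 sense and closes a thirteen-membered ring with little strain.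

Step 15
Reactants: 22 (3Z,7Z,10R,11E)-4,8,12-trimethyl-10-(triethylsilyloxy)-1-oxacyclotrideca-3,7,11-triene
Product: 24 (1S,2Z,6Z,9R,10R)-3,7-dimethyl-10-(prop-1-en-2-yl)-9-(triethylsilyloxy)cyclodeca-2,6-dien-1-ol, via C3-lithiated ether 23 (not isolated)
Conditions: s-BuLi (1.3 equiv), THF, −78 °C; AcOH, −78 °C
Reagents that add atoms: none
Why: This is a [2,3]-Wittig rearrangement run as a ring contraction, the reaction type known for thirteen-membered cyclic diallylic ethers that give germacrane-type 2-isopropenylcyclodecenols. s-BuLi removes an allylic α-oxy proton at C3 to give 23; its carbanion bonds to C4 through a five-membered envelope (C3, O, C12, C11, C4) while O–C12 breaks and C11=C12 forms, and the alkoxide formed pays for the strain of the smaller ring. The ten-membered ring closes by transannular suprafacial attack of C3 on the far alkene carbon of the opposite allyl arm, so no dilution is needed. C3 versus C4: the E geometry of C4=C11 and a transition state in which the five-membered array is trans-fused to the forming carbocycle (C2 exo) give the anti, ring-trans relationship of hydroxyl and isopropenyl. C4 versus C5: with C5–H eclipsing C4=C11 to avoid allylic 1,3-strain with the C13 methyl, the carbanion should enter anti to the C5–O bond (Felkin–Anh-type arrangement), which gives 4R beside 5R and hence 3S. Regioselectivity: lithiation at C12 could only rearrange by bonding to the fully substituted C1, whereas the C3 anion attacks the CH terminus C4. The reaction is kept at −78 °C and quenched cold so that the allyl anion keeps the Z geometry of C1=C2, no [1,2]-shift intervenes and the silyl group does not migrate to the new alkoxide.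

Step 16
Reactants: 24 (1S,2Z,6Z,9R,10R)-3,7-dimethyl-10-(prop-1-en-2-yl)-9-(triethylsilyloxy)cyclodeca-2,6-dien-1-ol
Product: 25 (1S,2Z,6Z,9R,10R)-3,7-dimethyl-10-(propan-2-yl)-9-(triethylsilyloxy)cyclodeca-2,6-dien-1-ol
Conditions: H2 (1 atm), RhCl(PPh3)3 (10 mol%), benzene, rt
Reagents that add atoms: none
Why: Homogeneous hydrogenation with RhCl(PPh3)3 reduces the unhindered 1,1-disubstituted alkene far faster than the two trisubstituted ring alkenes, so only C11=C12 is saturated.

Step 17
Reactants: 25 (1S,2Z,6Z,9R,10R)-3,7-dimethyl-10-(propan-2-yl)-9-(triethylsilyloxy)cyclodeca-2,6-dien-1-ol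
Product: 26 tert-butyl{[(1S,2Z,6Z,9R,10S)-3,7-dimethyl-10-(propan-2-yl)-9-(triethylsilyloxy)cyclodeca-2,6-dien-1-yl]oxy}dimethylsilane
Conditions: t-BuMe2SiOTf, 2,6-lutidine, CH2Cl2, −78 to 0 °C
Reagents that add atoms: tert-butyldimethylsilyl trifluoromethanesulfonate CC(C)(C)[Si](C)(C)OS(=O)(=O)C(F)(F)F
Why: A silyl triflate with a hindered pyridine base silylates the hindered allylic C3 hydroxyl in the cold without an alkoxide that could move the C5 silyl group; the descriptor at the isopropyl carbon changes by priority only.

Step 18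
Reactants: 26 tert-butyl{[(1S,2Z,6Z,9R,10S)-3,7-dimethyl-10-(propan-2-yl)-9-(triethylsilyloxy)cyclodeca-2,6-dien-1-yl]oxy}dimethylsilane
Product: 27 (1R,3Z,7Z,9S,10S)-9-(tert-butyldimethylsilyloxy)-3,7-dimethyl-10-(propan-2-yl)cyclodeca-3,7-dien-1-ol
Conditions: pyridinium p-toluenesulfonate (0.2 equiv), MeOH/CH2Cl2, 0 °C to rt
Reagents that add atoms: none
Why: Acid-catalysed methanolysis removes triethylsilyl ethers much faster than tert-butyldimethylsilyl ethers, so only the C5 oxygen is uncovered; the acid is too weak to ionise the allylic C3 ether or start transannular cyclisation.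

Step 19
Reactants: 28 4-hydroxybenzoic acid
Product: 30 4-(tert-butyldimethylsilyloxy)benzoic acid, via bis-silyl compound 29 (not isolated)
Conditions: t-BuMe2SiCl (2.2 equiv), imidazole, DMF, rt; then AcOH/THF/H2O, rt
Reagents that add atoms: tert-butyldimethylsilyl chloride CC(C)(C)[Si](C)(C)Cl
Why: Exhaustive silylation followed by selective hydrolysis of the labile silyl ester leaves the aryl silyl ether.

Step 20
Reactants: 27 (1R,3Z,7Z,9S,10S)-9-(tert-butyldimethylsilyloxy)-3,7-dimethyl-10-(propan-2-yl)cyclodeca-3,7-dien-1-ol; 30 4-(tert-butyldimethylsilyloxy)benzoic acid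
Product: 32 (1R,3Z,7Z,9S,10S)-9-(tert-butyldimethylsilyloxy)-3,7-dimethyl-10-(propan-2-yl)cyclodeca-3,7-dien-1-yl 4-(tert-butyldimethylsilyloxy)benzoate, via mixed anhydride 31 (not isolated)
Conditions: 30, 2,4,6-trichlorobenzoyl chloride, Et3N, toluene, rt; then 27, DMAP, rt to 40 °C
Reagents that add atoms: none
Why: Yamaguchi esterification; DMAP takes the less hindered aroyl group of the mixed anhydride and transfers it to the hindered C5 hydroxyl without touching a stereocentre.

Step 21
Reactants: 32 (1R,3Z,7Z,9S,10S)-9-(tert-butyldimethylsilyloxy)-3,7-dimethyl-10-(propan-2-yl)cyclodeca-3,7-dien-1-yl 4-(tert-butyldimethylsilyloxy)benzoate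
Product: 33 (1R,3Z,7Z,9S,10R)-9-hydroxy-3,7-dimethyl-10-(propan-2-yl)cyclodeca-3,7-dien-1-yl 4-hydroxybenzoate
Conditions: HF·pyridine, pyridine, THF, 0 °C to rt
Reagents that add atoms: none
Why: Buffered HF·pyridine cleaves both the aryl and the allylic silyl ether; the medium is not basic, so the benzoate should neither shift to the cis C3 hydroxyl nor be cleaved.

## Compound list

1 | prop-2-yn-1-ol | C#CCO | starting material
2 | dimethylaluminium (E)-3-(dimethylalumanyl)-2-methylprop-2-en-1-olate | C[Al](C)OC/C(C)=C/[Al](C)C | intermediate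
3 | (E)-3-iodo-2-methylprop-2-en-1-ol | OC/C(C)=C/I | intermediate
4 | 1-{[(E)-3-iodo-2-methylprop-2-enyl]oxymethyl}-4-methoxybenzene | COc1ccc(COC/C(C)=C/I)cc1 | intermediate
5 | (E)-3-(4-methoxybenzyloxy)-2-methylprop-1-enyllithium | COc1ccc(COC/C(C)=C/[Li])cc1 | intermediate
6 | (E)-4-(4-methoxybenzyloxy)-3-methylbut-2-enal | COc1ccc(COC/C(C)=C/C=O)cc1 | intermediate
7 | diisopinocampheylborinic ester of 8 (boron on the C5 oxygen) | COc1ccc(COC/C(C)=C/[C@@H](CC(C)=C)OB([C@H]2C[C@H]3C[C@@H]([C@@H]2C)C3(C)C)[C@H]2C[C@H]3C[C@@H]([C@@H]2C)C3(C)C)cc1 | intermediate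
8 | (2E,4R)-1-(4-methoxybenzyloxy)-2,6-dimethylhepta-2,6-dien-4-ol | COc1ccc(COC/C(C)=C/[C@H](O)CC(C)=C)cc1 | intermediate
9 | (2E,4R)-1-(4-methoxybenzyloxy)-2,6-dimethylhepta-2,6-dien-4-yl prop-2-enoate | COc1ccc(COC/C(C)=C/[C@H](OC(=O)C=C)CC(C)=C)cc1 | intermediate
10 | (6R)-6-[(E)-3-(4-methoxybenzyloxy)-2-methylprop-1-enyl]-4-methyl-5,6-dihydro-2H-pyran-2-one | COc1ccc(COC/C(C)=C/[C@H]2CC(C)=CC(=O)O2)cc1 | intermediate
11 | (6R)-6-[(E)-3-(4-methoxybenzyloxy)-2-methylprop-1-enyl]-4-methyl-5,6-dihydro-2H-pyran-2-ol (both anomers) | COc1ccc(COC/C(C)=C/[C@H]2CC(C)=CC(O)O2)cc1 | intermediate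
12 | (2Z,5R,6E)-5-hydroxy-8-(4-methoxybenzyloxy)-3,7-dimethylocta-2,6-dienal | COc1ccc(COC/C(C)=C/[C@H](O)C/C(C)=C\C=O)cc1 | intermediate
13 | (3Z,6R,7E)-9-(4-methoxybenzyloxy)-4,8-dimethylnona-1,3,7-trien-6-ol | COc1ccc(COC/C(C)=C/[C@H](O)C/C(C)=C\C=C)cc1 | intermediate
14 | (3Z,6R,7E)-9-(4-methoxybenzyloxy)-4,8-dimethyl-6-(triethylsilyloxy)nona-1,3,7-triene | COc1ccc(COC/C(C)=C/[C@H](O[Si](CC)(CC)CC)C/C(C)=C\C=C)cc1 | intermediate
15 | but-2-yn-1-ol | CC#CCO | starting material
16 | sodium 2,2-bis(2-methoxyethoxy)-3-methyl-2,5-dihydro-1,2-oxaluminol-2-uide | CC1=CCO[Al-]1(OCCOC)OCCOC.[Na+] | intermediate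
17 | (Z)-3-iodobut-2-en-1-ol | C/C(I)=C/CO | intermediate
18 | 9-[(3Z,6R,7E)-9-(4-methoxybenzyloxy)-4,8-dimethyl-6-(triethylsilyloxy)nona-3,7-dienyl]-9-borabicyclo[3.3.1]nonane | COc1ccc(COC/C(C)=C/[C@H](O[Si](CC)(CC)CC)C/C(C)=C\CCB2C3CCCC2CCC3)cc1 | intermediate
19 | (2Z,6Z,9R,10E)-12-(4-methoxybenzyloxy)-3,7,11-trimethyl-9-(triethylsilyloxy)dodeca-2,6,10-trien-1-ol | COc1ccc(COC/C(C)=C/[C@H](O[Si](CC)(CC)CC)C/C(C)=C\CC/C(C)=C\CO)cc1 | intermediate
20 | (2Z,6Z,9R,10E)-1-chloro-12-(4-methoxybenzyloxy)-3,7,11-trimethyl-9-(triethylsilyloxy)dodeca-2,6,10-triene | COc1ccc(COC/C(C)=C/[C@H](O[Si](CC)(CC)CC)C/C(C)=C\CC/C(C)=C\CCl)cc1 | intermediate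
21 | (2E,4R,6Z,10Z)-12-chloro-2,6,10-trimethyl-4-(triethylsilyloxy)dodeca-2,6,10-trien-1-ol | OC/C(C)=C/[C@H](O[Si](CC)(CC)CC)C/C(C)=C\CC/C(C)=C\CCl | intermediate
22 | (3Z,7Z,10R,11E)-4,8,12-trimethyl-10-(triethylsilyloxy)-1-oxacyclotrideca-3,7,11-triene (oxygen bridges C3 and C12; C5 silyl ether) | C/C1=C/COC/C(C)=C/[C@H](O[Si](CC)(CC)CC)C/C(C)=C\CC1 | intermediate
23 | C3-lithiated 22 (lithium on the ether CH2 next to C1=C2) | C/C1=C/C([Li])OC/C(C)=C/[C@H](O[Si](CC)(CC)CC)C/C(C)=C\CC1 | intermediate
24 | (1S,2Z,6Z,9R,10R)-3,7-dimethyl-10-(prop-1-en-2-yl)-9-(triethylsilyloxy)cyclodeca-2,6-dien-1-ol (ring locants: 3S OH; 4R isopropenyl; 5R silyl ether) | C/C1=C/[C@H](O)[C@@H](C(C)=C)[C@H](O[Si](CC)(CC)CC)C/C(C)=C\CC1 | intermediate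
25 | (1S,2Z,6Z,9R,10R)-3,7-dimethyl-10-(propan-2-yl)-9-(triethylsilyloxy)cyclodeca-2,6-dien-1-ol | C/C1=C/[C@H](O)[C@@H](C(C)C)[C@H](O[Si](CC)(CC)CC)C/C(C)=C\CC1 | intermediate
26 | tert-butyl{[(1S,2Z,6Z,9R,10S)-3,7-dimethyl-10-(propan-2-yl)-9-(triethylsilyloxy)cyclodeca-2,6-dien-1-yl]oxy}dimethylsilane | C/C1=C/[C@H](O[Si](C)(C)C(C)(C)C)[C@@H](C(C)C)[C@H](O[Si](CC)(CC)CC)C/C(C)=C\CC1 | intermediate
27 | (1R,3Z,7Z,9S,10S)-9-(tert-butyldimethylsilyloxy)-3,7-dimethyl-10-(propan-2-yl)cyclodeca-3,7-dien-1-ol | C/C1=C/[C@H](O[Si](C)(C)C(C)(C)C)[C@@H](C(C)C)[C@H](O)C/C(C)=C\CC1 | intermediate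
28 | 4-hydroxybenzoic acid | OC(=O)c1ccc(O)cc1 | starting material
29 | tert-butyldimethylsilyl 4-(tert-butyldimethylsilyloxy)benzoate | CC(C)(C)[Si](C)(C)OC(=O)c1ccc(O[Si](C)(C)C(C)(C)C)cc1 | intermediate
30 | 4-(tert-butyldimethylsilyloxy)benzoic acid | CC(C)(C)[Si](C)(C)Oc1ccc(cc1)C(O)=O | intermediate
31 | 4-(tert-butyldimethylsilyloxy)benzoic 2,4,6-trichlorobenzoic anhydride | CC(C)(C)[Si](C)(C)Oc1ccc(cc1)C(=O)OC(=O)c1c(Cl)cc(Cl)cc1Cl | intermediate
32 | (1R,3Z,7Z,9S,10S)-9-(tert-butyldimethylsilyloxy)-3,7-dimethyl-10-(propan-2-yl)cyclodeca-3,7-dien-1-yl 4-(tert-butyldimethylsilyloxy)benzoate | C/C1=C/[C@H](O[Si](C)(C)C(C)(C)C)[C@@H](C(C)C)[C@H](OC(=O)c2ccc(O[Si](C)(C)C(C)(C)C)cc2)C/C(C)=C\CC1 | intermediate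
33 | (1R,3Z,7Z,9S,10R)-9-hydroxy-3,7-dimethyl-10-(propan-2-yl)cyclodeca-3,7-dien-1-yl 4-hydroxybenzoate | C/C1=C/[C@H](O)[C@@H](C(C)C)[C@H](OC(=O)c2ccc(O)cc2)C/C(C)=C\CC1 | target

## Step count and least certain steps

Total: 21 steps. Longest linear sequence: 19 steps (steps 1–9, 11–18, 20 and 21); steps 10 and 19 are side branches.

Step 15 (key step).
- What may go wrong: removal of an ether proton at C12 in place of C3, a competing [1,2]-shift, too little facial discrimination at C4 by the C5 stereocentre, or migration of the silyl group to the new alkoxide.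
- Fallback: make the same C3–C4 bond from an open chain by allylchromium addition. It sets out from 19 and rejoins at 24.
 - MnO2 in CH2Cl2 should oxidise the Z allylic alcohol to (2Z,6Z,9R,10E)-12-(4-methoxybenzyloxy)-3,7,11-trimethyl-9-(triethylsilyloxy)dodeca-2,6,10-trienal F1.
 - Buffered DDQ should free the C12 hydroxyl to give the hydroxy enal F2.
 - CBr4/PPh3 should give the bromo enal F3.
 - CrCl2 in THF at high dilution should add the allylchromium through C4 to the C3 aldehyde in a chair transition state (anti hydroxyl and isopropenyl), giving 24.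
 - Chromium-mediated closure of ω-formyl allylic bromides to 2-isopropenylcyclodecenols is known chemistry.

Step 14.
- What may go wrong: intermolecular etherification (oligomers), loss of HCl from the allylic chloride, or SN2′ attack.
- Fallback: form the ether bond between two molecules and close the ring at C10–C1. It sets out from 14 and rejoins at 22.
 - Buffered DDQ should give (2E,4R,6Z)-2,6-dimethyl-4-(triethylsilyloxy)nona-2,6,8-trien-1-ol F4.
 - Its sodium alkoxide is alkylated with (Z)-1-bromo-3-iodobut-2-ene F5 (from 17 with CBr4/PPh3) to give the iodoalkenyl dienyl ether F6.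
 - 9-BBN-H adds to the terminal alkene to give the alkylborane F7.
 - PdCl2(dppf)/Cs2CO3 at high dilution should close the ring by intramolecular B-alkyl Suzuki–Miyaura coupling to 22.

Step 8.
- What may go wrong: Z to E isomerisation of the open hydroxy enal under the basic ylide conditions, or incomplete ring opening of the lactol.
- Fallback: open the lactone as an amide and olefinate a protected enal in the cold. It sets out from 10 and rejoins at 14, replacing steps 7–9.
 - Me3Al/MeNH(OMe)·HCl should give the (2Z)-5-hydroxy Weinreb amide F8.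
 - Et3SiCl/imidazole gives the silyl ether F9.
 - i-Bu2AlH at −78 °C gives the (2Z)-enal F10.
 - Ph3P=CH2 at −78 °C should give 14.

Step 6.
- What may go wrong: metathesis at the trisubstituted C4=C11 alkene (five-membered lactone with loss of the C12 arm), or dimerisation.
- Fallback: build the lactone by cycloaddition instead of metathesis. It sets out from 6 and rejoins at 10, replacing steps 4–6.
 - 6 reacts with 1-methoxy-3-methyl-1-(trimethylsilyloxy)buta-1,3-diene under a Ti(OiPr)4/BINOL catalyst (enantiomer chosen for the 6R lactone), followed by mild acid.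
 - This enantioselective vinylogous aldol–lactonisation (formal hetero-Diels–Alder reaction) is a known reaction type and should give 10 directly.
 - It makes no compound outside the list (entry F0).

## Further compounds

F1 | step 15 | (2Z,6Z,9R,10E)-12-(4-methoxybenzyloxy)-3,7,11-trimethyl-9-(triethylsilyloxy)dodeca-2,6,10-trienal | COc1ccc(COC/C(C)=C/[C@H](O[Si](CC)(CC)CC)C/C(C)=C\CC/C(C)=C\C=O)cc1
F2 | step 15 | (2Z,6Z,9R,10E)-12-hydroxy-3,7,11-trimethyl-9-(triethylsilyloxy)dodeca-2,6,10-trienal | OC/C(C)=C/[C@H](O[Si](CC)(CC)CC)C/C(C)=C\CC/C(C)=C\C=O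
F3 | step 15 | (2Z,6Z,9R,10E)-12-bromo-3,7,11-trimethyl-9-(triethylsilyloxy)dodeca-2,6,10-trienal | BrC/C(C)=C/[C@H](O[Si](CC)(CC)CC)C/C(C)=C\CC/C(C)=C\C=O
F4 | step 14 | (2E,4R,6Z)-2,6-dimethyl-4-(triethylsilyloxy)nona-2,6,8-trien-1-ol | OC/C(C)=C/[C@H](O[Si](CC)(CC)CC)C/C(C)=C\C=C
F5 | step 14 | (Z)-1-bromo-3-iodobut-2-ene | C/C(I)=C/CBr
F6 | step 14 | (Z)-3-iodobut-2-enyl ether of F4 | C/C(I)=C/COC/C(C)=C/[C@H](O[Si](CC)(CC)CC)C/C(C)=C\C=C
F7 | step 14 | 9-borabicyclo[3.3.1]nonan-9-yl adduct of F6 at the terminal carbon (C10) | C/C(I)=C/COC/C(C)=C/[C@H](O[Si](CC)(CC)CC)C/C(C)=C\CCB1C2CCCC1CCC2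
F8 | step 8 | (2Z,5R,6E)-5-hydroxy-N-methoxy-8-(4-methoxybenzyloxy)-N,3,7-trimethylocta-2,6-dienamide | COc1ccc(COC/C(C)=C/[C@H](O)C/C(C)=C\C(=O)N(C)OC)cc1
F9 | step 8 | (2Z,5R,6E)-N-methoxy-8-(4-methoxybenzyloxy)-N,3,7-trimethyl-5-(triethylsilyloxy)octa-2,6-dienamide | COc1ccc(COC/C(C)=C/[C@H](O[Si](CC)(CC)CC)C/C(C)=C\C(=O)N(C)OC)cc1
F10 | step 8 | (2Z,5R,6E)-8-(4-methoxybenzyloxy)-3,7-dimethyl-5-(triethylsilyloxy)octa-2,6-dienal | COc1ccc(COC/C(C)=C/[C@H](O[Si](CC)(CC)CC)C/C(C)=C\C=O)cc1
F0 | step 6 | none | none
A1 | alternative 1 | ten-membered Z,Z-diene with C10 phenylsulfonyl, C3 tert-butyldimethylsilyl ether and C5 4-methoxybenzyl ether (C10 epimers) | C/C1=C/[C@H](O[Si](C)(C)C(C)(C)C)[C@@H](C(C)C)[C@H](OCc2ccc(OC)cc2)C/C(C)=C\CC1S(=O)(=O)c3ccccc3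
A2 | alternative 1 | open-chain C9 allylic chloride with C10 allylic phenyl sulfone | O=S(=O)(c1ccccc1)C/C(C)=C\[C@H](O[Si](C)(C)C(C)(C)C)[C@@H](C(C)C)[C@H](OCc1ccc(OC)cc1)C/C(C)=C\CCl
A3 | alternative 2 | (4Z,8Z)-5,9-dimethyl-2-(propan-2-yl)cyclodeca-4,8-diene-1,3-dione | C/C1=C/C(=O)C(C(C)C)C(=O)C/C(C)=C\CC1
A4 | alternative 2 | (2Z,6Z)-3,7-dimethylcycloocta-2,6-dienone | O=C1/C=C(C)\CC/C=C(C)\C1
A5 | alternative 2 | trimethylsilyl dienol ether of A4 (enol ether toward C8) | C[Si](C)(C)O/C1=C/C(C)=C\CC/C(C)=C\1
A6 | alternative 2 | chloro(propan-2-yl)ketene | CC(C)C(Cl)=C=O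
A7 | alternative 3 | ten-membered Z,Z-dienol with free C5 hydroxyl, C4 isopropenyl and C3 tert-butyldimethylsilyl ether | C/C1=C/[C@H](O[Si](C)(C)C(C)(C)C)[C@@H](C(C)=C)[C@H](O)C/C(C)=C\CC1
A8 | alternative 3 | open-chain Z,Z-dienal (C5 aldehyde) with C12 allylic bromide and C3 tert-butyldimethylsilyl ether | O=CC/C(C)=C\CC/C(C)=C\[C@H](O[Si](C)(C)C(C)(C)C)/C=C(\C)CBr
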